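**Plan**

- The target is read as epigallocatechin-(4β→8)-epigallocatechin 3-O-gallate-(4β→8)-epigallocatechin: units T (upper), M (middle, galloylated) and B (lower), each (2R,3R).
- Retrosynthetic cuts, in order: the twenty benzyl ethers and a C8 bromine cap on T; C4(T)–C8(M); the gallate ester; O1–C2 of M; C2–aryl of M; then C3–C4 and O1–C2 (lactol) of M together; last the carbinol C–C8(B) bond.
- Forward: lithiated B adds to a ring A salicylaldehyde; ring C of M is grown on that carbinol (lactol, lactone, aryl ketone, alcohol, flavan); the gallate is attached, T is coupled, and all benzyl groups are removed.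
- Enabling feature: in ring C of M, C4 is a diarylmethine carbon bonded to C4a of ring A and to C8 of B, its neighbour C3 bears oxygen, and O1 sits on ring A ortho to C4a. Ring A with O1 and C4 is therefore a latent o-quinone methide, and C2–C3 with its oxygen is a glycolaldehyde enamine.
- Stereochemistry: B and T come from natural EGC; C3 and C4 of M from the catalyst-controlled enamine addition; C2 of M from chelation-controlled ketone reduction followed by invertive ring closure; C4 of T from attack anti to its C2 and C3 substituents.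

Key step: step 8

Remark: flavan numbering is used within each unit, and "EGC" in a name means the (2R,3R)-flavan skeleton of epigallocatechin. The carbinol centre of 9 and 10 is carried as both epimers because it is lost in step 8. The C3 oxygen of M is carried as an allyl ether, which chelates in step 13 and is removed without oxidant in step 15.

**Step 1**
Reactants: 1 (−)-epigallocatechin (EGC)
Product: 3 3,5,7,3',4',5'-hexa-O-benzyl-EGC, via 5,7,3',4',5'-penta-O-benzyl-EGC 2 (not isolated)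
Conditions: BnBr, K2CO3, DMF, −10 °C → rt; then NaH, n-Bu4NI (cat.), 0 °C → rt
Reagents that add atoms: benzyl bromide, BrCc1ccccc1
Why: Williamson etherification in two stages, in which K2CO3 is basic enough for the five phenols but too weak to open ring C through a quinone methide of the pyrogallol ring (so C2 should not epimerise), and NaH then alkylates the secondary C3 hydroxyl once no free phenol is left.

**Step 2**
Reactants: 3 hexa-O-benzyl-EGC
Product: 4 8-bromo-hexa-O-benzyl-EGC
Conditions: NBS (1.0 equiv), CH2Cl2, −78 → 0 °C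
Reagents that add atoms: N-bromosuccinimide, O=C1CCC(=O)N1Br
Why: Electrophilic aromatic bromination, for which C8 is the most nucleophilic ring A position of a 5,7-dialkoxyflavan, so one equivalent of NBS at low temperature should brominate there only.

**Step 3**
Reactants: 5 2,4,6-trihydroxybenzaldehyde
Product: 6 2,4-bis(benzyloxy)-6-hydroxybenzaldehyde
Conditions: BnBr (2.1 equiv), K2CO3, DMF, 0 °C → rt
Reagents that add atoms: benzyl bromide, BrCc1ccccc1
Why: Williamson etherification in which the 4-hydroxyl and one ortho hydroxyl react while the remaining ortho hydroxyl is held in a hydrogen bond to the aldehyde and should stay free under stoichiometric control.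

**Step 4**
Reactants: 6 2,4-bis(benzyloxy)-6-hydroxybenzaldehyde
Product: 7 2-(allyloxy)-4,6-bis(benzyloxy)benzaldehyde
Conditions: allyl bromide, K2CO3, DMF, 50 °C
Reagents that add atoms: allyl bromide, C=CCBr
Why: Williamson etherification of the chelated phenol, which needs only mild heating with the reactive allyl halide and gives a phenol protecting group that can later be removed without acid.

**Step 5**
Reactants: 4 8-bromo-hexa-O-benzyl-EGC; 7 2-(allyloxy)-4,6-bis(benzyloxy)benzaldehyde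
Product: 9 [2-(allyloxy)-4,6-bis(benzyloxy)phenyl](hexa-O-benzyl-EGC-8-yl)methanol (both carbinol epimers), via 8-lithio-hexa-O-benzyl-EGC 8 (not isolated)
Conditions: 4, n-BuLi, THF, −78 °C; then 7, −78 → −40 °C; aq. NH4Cl
Reagents that add atoms: none
Why: Bromine–lithium exchange followed by 1,2-addition of the aryllithium to the aldehyde, where the exchange outruns any attack on the benzyl ethers at −78 °C and the new carbinol centre needs no control because it becomes the trigonal methide carbon in step 8.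

**Step 6**
Reactants: 9 allyl-protected diaryl carbinol
Product: 10 [2,4-bis(benzyloxy)-6-hydroxyphenyl](hexa-O-benzyl-EGC-8-yl)methanol (both carbinol epimers)
Conditions: Pd(PPh3)4 (5 mol %), morpholine, THF, rt; filtration through Et3N-deactivated silica
Reagents that add atoms: none
Why: Tsuji–Trost deallylation, in which zerovalent palladium ionises the aryl allyl ether to a π-allyl complex that morpholine captures under neutral conditions that should leave the acid-labile benzhydrol untouched.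

**Step 7**
Reactants: 11 3-(allyloxy)propane-1,2-diol
Product: 12 (allyloxy)acetaldehyde
Conditions: NaIO4, CH2Cl2/H2O, rt
Reagents that add atoms: none
Why: Malaprade glycol cleavage of the terminal 1,2-diol gives the aldehyde without touching the allyl ether.

**Step 8**
Reactants: 10 o-hydroxybenzhydrol; 12 (allyloxy)acetaldehyde
Product: 15 3α-(allyloxy)-5,7-bis(benzyloxy)-4β-(hexa-O-benzyl-EGC-8-yl)chroman-2-ol (3R; 3,4-trans; both anomers), via o-quinone methide 13 (not isolated), via open-chain hydroxy aldehyde 14 (not isolated)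
Conditions: (S)-α,α-diphenylprolinol trimethylsilyl ether (20 mol %), PhCO2H (20 mol %), 12 (3 equiv), CH2Cl2, 0 °C → rt
Reagents that add atoms: none
Why: The acid cocatalyst ionises the doubly trioxygenated benzhydrol 10 to the o-quinone methide 13 (in equilibrium with its protonated benzhydryl cation form), and the E-enamine formed from 12 and the (S)-prolinol ether adds through its α-carbon to the methide carbon, which rearomatises ring A and creates the C3–C4 bond. The closest known reaction type is the secondary-amine-catalysed formal [4+2] of in situ generated o-quinone methides with enolisable aldehydes (enamine Michael addition, then hemiacetalisation), with the SN1-type α-benzhydrylation of aldehydes by stabilised diaryl carbinols and the enamine Michael additions of α-alkoxy aldehydes as further analogies. Hydrolysis of the iminium frees aldehyde 14, and ring C of unit M closes by 6-exo-trig attack of the liberated phenol oxygen on the aldehyde carbon, giving the lactol as anomers that converge in step 9. C3 is set by the catalyst, whose diphenyl(silyloxy)methyl group blocks one face of the s-trans E-enamine so that the electrophile enters from the other face and the (R) centre should result; C4 follows from the synclinal approach of that face to the E-methide, the topology that gives syn Michael adducts and maps onto the 3,4-trans lactol. The step needs catalyst control to override any bias from unit B and needs a single methide: the stereocentres of unit B lie four and five bonds from the reacting carbon on the far side of its pyran ring, and only one phenol of ring A is free, so only one quinone methide can form and the enamine, used in excess, should meet it before it self-condenses.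

**Step 9**
Reactants: 15 lactol
Product: 16 3α-(allyloxy)-5,7-bis(benzyloxy)-4β-(hexa-O-benzyl-EGC-8-yl)chroman-2-one (3,4-trans dihydrocoumarin)
Conditions: Dess–Martin periodinane, CH2Cl2, 0 °C → rt
Reagents that add atoms: none
Why: Dess–Martin oxidation of the lactol to the lactone removes the anomeric centre and should not affect the allyl ether, the benzyl ethers or the C3 and C4 centres.

**Step 10**
Reactants: 17 5-bromo-1,2,3-trimethoxybenzene
Product: 18 5-bromobenzene-1,2,3-triol
Conditions: BBr3, CH2Cl2, −78 °C → rt; H2O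
Reagents that add atoms: none
Why: Lewis acid ether cleavage, in which BBr3 demethylates all three aryl methyl ethers and leaves the aryl bromide intact.

**Step 11**
Reactants: 18 5-bromobenzene-1,2,3-triol
Product: 19 5-bromo-1,2,3-tris(benzyloxy)benzene
Conditions: BnBr, K2CO3, DMF, 60 °C (argon)
Reagents that add atoms: benzyl bromide, BrCc1ccccc1
Why: Williamson etherification of the three phenols under standard carbonate conditions.

**Step 12**
Reactants: 19 5-bromo-1,2,3-tris(benzyloxy)benzene; 16 lactone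
Product: 21 (2R)-2-(allyloxy)-3-[2,4-bis(benzyloxy)-6-hydroxyphenyl]-3-(hexa-O-benzyl-EGC-8-yl)-1-[3,4,5-tris(benzyloxy)phenyl]propan-1-one (C3 and C4 of unit M as in 16), via 3,4,5-tris(benzyloxy)phenyllithium 20 (not isolated)
Conditions: 19, n-BuLi, THF, −78 °C; then 16 (slow addition of the aryllithium to the lactone), −78 °C; aq. NH4Cl at −78 °C
Reagents that add atoms: none
Why: Bromine–lithium exchange and addition of the aryllithium to the lactone carbonyl (acyl substitution stopped at the ketone stage), where the lithium hemiketal is held by chelation to the C3 allyloxy oxygen at −78 °C and is quenched cold, so that neither a second addition nor enolisation at C3 should occur.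

**Step 13**
Reactants: 21 α-allyloxy aryl ketone
Product: 22 (1S,2R)-2-(allyloxy)-3-[2,4-bis(benzyloxy)-6-hydroxyphenyl]-3-(hexa-O-benzyl-EGC-8-yl)-1-[3,4,5-tris(benzyloxy)phenyl]propan-1-ol (anti alcohol)
Conditions: Zn(BH4)2, Et2O/CH2Cl2, −30 → 0 °C; aq. NH4Cl
Reagents that add atoms: none
Why: Chelation-controlled (Cram chelate) reduction, in which zinc bridges the ketone oxygen and the α-allyloxy oxygen and hydride enters from the side of the α-hydrogen, which should give the anti (erythro) alcohol with the (S) configuration at the new carbinol carbon.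

**Step 14**
Reactants: 22 anti alcohol with free phenol
Product: 23 3-O-allyl-5,7,3',4',5'-penta-O-benzyl-EGC-(4β→8)-hexa-O-benzyl-EGC
Conditions: PPh3, DIAD, THF (0.01 M), 0 °C → rt
Reagents that add atoms: none
Why: Intramolecular Mitsunobu etherification, in which the phenol displaces the activated benzylic oxygen in an SN2 6-exo-tet closure with inversion, turning the (S) carbinol into (R)-C2 with the aryl group cis to the C3 oxygen, while the electron-withdrawing C3 alkoxy group disfavours the ionisation that would scramble C2.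

**Step 15**
Reactants: 23 3-O-allyl dimer
Product: 25 5,7,3',4',5'-penta-O-benzyl-EGC-(4β→8)-hexa-O-benzyl-EGC (free 3-OH on unit M), via prop-1-enyl ether 24 (not isolated)
Conditions: [Ir(cod)(PMePh2)2]PF6 (5 mol %, H2-activated, then argon), THF, rt; then 1 M HCl, THF/H2O, rt
Reagents that add atoms: none
Why: Iridium-catalysed isomerisation of the allyl ether to the prop-1-enyl ether followed by mild acid hydrolysis of this enol ether, two stages that benzyl ethers and the interflavan bond should survive.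

**Step 16**
Reactants: 25 dimer with free 3-OH on unit M; 26 3,4,5-tris(benzyloxy)benzoic acid
Product: 27 3-O-[3,4,5-tris(benzyloxy)benzoyl]-penta-O-benzyl-EGC-(4β→8)-hexa-O-benzyl-EGC
Conditions: 26, DCC, DMAP, CH2Cl2, rt
Reagents that add atoms: none
Why: Steglich esterification, the usual way to place a protected galloyl group on the hindered axial C3 hydroxyl of benzylated epi-type flavans.

**Step 17**
Reactants: 4 8-bromo-hexa-O-benzyl-EGC
Product: 28 8-bromo-4β-(2-ethoxyethoxy)-hexa-O-benzyl-EGC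
Conditions: DDQ, 2-ethoxyethanol, CH2Cl2, rt
Reagents that add atoms: 2-ethoxyethanol, CCOCCO
Why: DDQ benzylic oxidation, in which hydride abstraction from C4 (activated by the three ring A oxygens) gives a cation that the alcohol should trap trans to the C3 benzyloxy group, a centre that is lost again on ionisation in step 18.

**Step 18**
Reactants: 27 galloylated dimer; 28 bromine-capped C4 ether of unit T
Product: 29 8-bromo-hexa-O-benzyl-EGC-(4β→8)-[3-O-tris(benzyloxy)benzoyl-penta-O-benzyl-EGC]-(4β→8)-hexa-O-benzyl-EGC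
Conditions: TMSOTf (0.3 equiv), 4 Å MS, CH2Cl2, −78 → −40 °C; Et3N
Reagents that add atoms: none
Why: Lewis acid promoted Friedel–Crafts-type arylation of a flavan-4-yl cation, in which C8 of unit M (the most nucleophilic free ring A position of the dimer) should attack anti to the α-oriented C2 aryl and C3 benzyloxy groups to give the 4β bond, while the C8 bromine keeps unit T from acting as a nucleophile and oligomerising.

**Step 19**
Reactants: 29 protected trimer
Product: 30 epigallocatechin-(4β→8)-epigallocatechin 3-O-gallate-(4β→8)-epigallocatechin (CNP0278699.1)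
Conditions: H2 (1 atm), Pd(OH)2/C, THF/MeOH/H2O, rt
Reagents that add atoms: none
Why: Catalytic hydrogenolysis should cleave all twenty benzyl ethers and the aryl C–Br bond in one operation and leave the gallate ester and both interflavan bonds intact.

**Compound list**

1 | (−)-epigallocatechin (EGC) | O[C@@H]1Cc2c(O)cc(O)cc2O[C@@H]1c1cc(O)c(O)c(O)c1 | starting material
2 | 5,7,3',4',5'-penta-O-benzyl-EGC | O[C@@H]1Cc2c(OCc3ccccc3)cc(OCc3ccccc3)cc2O[C@@H]1c1cc(OCc2ccccc2)c(OCc2ccccc2)c(OCc2ccccc2)c1 | intermediate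
3 | 3,5,7,3',4',5'-hexa-O-benzyl-EGC | c1ccccc1CO[C@@H]1Cc2c(OCc3ccccc3)cc(OCc3ccccc3)cc2O[C@@H]1c1cc(OCc2ccccc2)c(OCc2ccccc2)c(OCc2ccccc2)c1 | intermediate
4 | 8-bromo-hexa-O-benzyl-EGC | c1ccccc1CO[C@@H]1Cc2c(OCc3ccccc3)cc(OCc3ccccc3)c(Br)c2O[C@@H]1c1cc(OCc2ccccc2)c(OCc2ccccc2)c(OCc2ccccc2)c1 | intermediate
5 | 2,4,6-trihydroxybenzaldehyde | O=Cc1c(O)cc(O)cc1O | starting material
6 | 2,4-bis(benzyloxy)-6-hydroxybenzaldehyde | O=Cc1c(O)cc(OCc2ccccc2)cc1OCc1ccccc1 | intermediate
7 | 2-(allyloxy)-4,6-bis(benzyloxy)benzaldehyde | C=CCOc1cc(OCc2ccccc2)cc(OCc2ccccc2)c1C=O | intermediate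
8 | 8-lithio-hexa-O-benzyl-EGC | c1ccccc1CO[C@@H]1Cc2c(OCc3ccccc3)cc(OCc3ccccc3)c([Li])c2O[C@@H]1c1cc(OCc2ccccc2)c(OCc2ccccc2)c(OCc2ccccc2)c1 | intermediate
9 | [2-(allyloxy)-4,6-bis(benzyloxy)phenyl](hexa-O-benzyl-EGC-8-yl)methanol, carbinol epimers | c1ccccc1CO[C@@H]1Cc2c(OCc3ccccc3)cc(OCc3ccccc3)c(C(O)c3c(OCC=C)cc(OCc4ccccc4)cc3OCc3ccccc3)c2O[C@@H]1c1cc(OCc2ccccc2)c(OCc2ccccc2)c(OCc2ccccc2)c1 | intermediate
10 | [2,4-bis(benzyloxy)-6-hydroxyphenyl](hexa-O-benzyl-EGC-8-yl)methanol, carbinol epimers | c1ccccc1CO[C@@H]1Cc2c(OCc3ccccc3)cc(OCc3ccccc3)c(C(O)c3c(O)cc(OCc4ccccc4)cc3OCc3ccccc3)c2O[C@@H]1c1cc(OCc2ccccc2)c(OCc2ccccc2)c(OCc2ccccc2)c1 | intermediate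
11 | 3-(allyloxy)propane-1,2-diol | C=CCOCC(O)CO | starting material
12 | (allyloxy)acetaldehyde | C=CCOCC=O | intermediate
13 | o-quinone methide of 10, 3,5-bis(benzyloxy)-6-[(hexa-O-benzyl-EGC-8-yl)methylidene]cyclohexa-2,4-dien-1-one | c1ccccc1CO[C@@H]1Cc2c(OCc3ccccc3)cc(OCc3ccccc3)c(C=C3C(=O)C=C(OCc4ccccc4)C=C3OCc3ccccc3)c2O[C@@H]1c1cc(OCc2ccccc2)c(OCc2ccccc2)c(OCc2ccccc2)c1 | intermediate
14 | (2R)-2-(allyloxy)-3-[2,4-bis(benzyloxy)-6-hydroxyphenyl]-3-(hexa-O-benzyl-EGC-8-yl)propanal, open form of 15 | c1ccccc1CO[C@@H]1Cc2c(OCc3ccccc3)cc(OCc3ccccc3)c([C@@H](c3c(O)cc(OCc4ccccc4)cc3OCc3ccccc3)[C@@H](OCC=C)C=O)c2O[C@@H]1c1cc(OCc2ccccc2)c(OCc2ccccc2)c(OCc2ccccc2)c1 | intermediate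
15 | 3α-(allyloxy)-5,7-bis(benzyloxy)-4β-(hexa-O-benzyl-EGC-8-yl)chroman-2-ol, 3,4-trans, anomers | c1ccccc1CO[C@@H]1Cc2c(OCc3ccccc3)cc(OCc3ccccc3)c([C@H]3c4c(OCc5ccccc5)cc(OCc5ccccc5)cc4OC(O)[C@@H]3OCC=C)c2O[C@@H]1c1cc(OCc2ccccc2)c(OCc2ccccc2)c(OCc2ccccc2)c1 | intermediate
16 | 3α-(allyloxy)-5,7-bis(benzyloxy)-4β-(hexa-O-benzyl-EGC-8-yl)chroman-2-one | c1ccccc1CO[C@@H]1Cc2c(OCc3ccccc3)cc(OCc3ccccc3)c([C@H]3c4c(OCc5ccccc5)cc(OCc5ccccc5)cc4OC(=O)[C@@H]3OCC=C)c2O[C@@H]1c1cc(OCc2ccccc2)c(OCc2ccccc2)c(OCc2ccccc2)c1 | intermediate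
17 | 5-bromo-1,2,3-trimethoxybenzene | COc1cc(Br)cc(OC)c1OC | starting material
18 | 5-bromobenzene-1,2,3-triol | Oc1cc(Br)cc(O)c1O | intermediate
19 | 5-bromo-1,2,3-tris(benzyloxy)benzene | Brc1cc(OCc2ccccc2)c(OCc2ccccc2)c(OCc2ccccc2)c1 | intermediate
20 | 3,4,5-tris(benzyloxy)phenyllithium | [Li]c1cc(OCc2ccccc2)c(OCc2ccccc2)c(OCc2ccccc2)c1 | intermediate
21 | (2R)-2-(allyloxy)-3-[2,4-bis(benzyloxy)-6-hydroxyphenyl]-3-(hexa-O-benzyl-EGC-8-yl)-1-[3,4,5-tris(benzyloxy)phenyl]propan-1-one | c1ccccc1CO[C@@H]1Cc2c(OCc3ccccc3)cc(OCc3ccccc3)c([C@@H](c3c(O)cc(OCc4ccccc4)cc3OCc3ccccc3)[C@@H](OCC=C)C(=O)c3cc(OCc4ccccc4)c(OCc4ccccc4)c(OCc4ccccc4)c3)c2O[C@@H]1c1cc(OCc2ccccc2)c(OCc2ccccc2)c(OCc2ccccc2)c1 | intermediate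
22 | (1S,2R)-2-(allyloxy)-3-[2,4-bis(benzyloxy)-6-hydroxyphenyl]-3-(hexa-O-benzyl-EGC-8-yl)-1-[3,4,5-tris(benzyloxy)phenyl]propan-1-ol, anti alcohol | c1ccccc1CO[C@@H]1Cc2c(OCc3ccccc3)cc(OCc3ccccc3)c([C@@H](c3c(O)cc(OCc4ccccc4)cc3OCc3ccccc3)[C@@H](OCC=C)[C@@H](O)c3cc(OCc4ccccc4)c(OCc4ccccc4)c(OCc4ccccc4)c3)c2O[C@@H]1c1cc(OCc2ccccc2)c(OCc2ccccc2)c(OCc2ccccc2)c1 | intermediate
23 | 3-O-allyl-5,7,3',4',5'-penta-O-benzyl-EGC-(4β→8)-hexa-O-benzyl-EGC | C=CCO[C@@H]1[C@@H](c2c(OCc3ccccc3)cc(OCc3ccccc3)c3c2O[C@H](c2cc(OCc4ccccc4)c(OCc4ccccc4)c(OCc4ccccc4)c2)[C@H](OCc2ccccc2)C3)c2c(OCc3ccccc3)cc(OCc3ccccc3)cc2O[C@@H]1c1cc(OCc2ccccc2)c(OCc2ccccc2)c(OCc2ccccc2)c1 | intermediate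
24 | 3-O-[(E)-prop-1-enyl]-penta-O-benzyl-EGC-(4β→8)-hexa-O-benzyl-EGC | C/C=C/O[C@@H]1[C@@H](c2c(OCc3ccccc3)cc(OCc3ccccc3)c3c2O[C@H](c2cc(OCc4ccccc4)c(OCc4ccccc4)c(OCc4ccccc4)c2)[C@H](OCc2ccccc2)C3)c2c(OCc3ccccc3)cc(OCc3ccccc3)cc2O[C@@H]1c1cc(OCc2ccccc2)c(OCc2ccccc2)c(OCc2ccccc2)c1 | intermediate
25 | 5,7,3',4',5'-penta-O-benzyl-EGC-(4β→8)-hexa-O-benzyl-EGC, free 3-OH on unit M | O[C@@H]1[C@@H](c2c(OCc3ccccc3)cc(OCc3ccccc3)c3c2O[C@H](c2cc(OCc4ccccc4)c(OCc4ccccc4)c(OCc4ccccc4)c2)[C@H](OCc2ccccc2)C3)c2c(OCc3ccccc3)cc(OCc3ccccc3)cc2O[C@@H]1c1cc(OCc2ccccc2)c(OCc2ccccc2)c(OCc2ccccc2)c1 | intermediate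
26 | 3,4,5-tris(benzyloxy)benzoic acid | OC(=O)c1cc(OCc2ccccc2)c(OCc2ccccc2)c(OCc2ccccc2)c1 | starting material
27 | 3-O-[3,4,5-tris(benzyloxy)benzoyl]-penta-O-benzyl-EGC-(4β→8)-hexa-O-benzyl-EGC | O=C(O[C@@H]1[C@@H](c2c(OCc3ccccc3)cc(OCc3ccccc3)c3c2O[C@H](c2cc(OCc4ccccc4)c(OCc4ccccc4)c(OCc4ccccc4)c2)[C@H](OCc2ccccc2)C3)c2c(OCc3ccccc3)cc(OCc3ccccc3)cc2O[C@@H]1c1cc(OCc2ccccc2)c(OCc2ccccc2)c(OCc2ccccc2)c1)c1cc(OCc2ccccc2)c(OCc2ccccc2)c(OCc2ccccc2)c1 | intermediate
28 | 8-bromo-4β-(2-ethoxyethoxy)-hexa-O-benzyl-EGC | CCOCCO[C@H]1c2c(OCc3ccccc3)cc(OCc3ccccc3)c(Br)c2O[C@H](c2cc(OCc3ccccc3)c(OCc3ccccc3)c(OCc3ccccc3)c2)[C@@H]1OCc1ccccc1 | intermediate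
29 | 8-bromo-hexa-O-benzyl-EGC-(4β→8)-[3-O-tris(benzyloxy)benzoyl-penta-O-benzyl-EGC]-(4β→8)-hexa-O-benzyl-EGC | O=C(O[C@@H]1[C@@H](c2c(OCc3ccccc3)cc(OCc3ccccc3)c3c2O[C@H](c2cc(OCc4ccccc4)c(OCc4ccccc4)c(OCc4ccccc4)c2)[C@H](OCc2ccccc2)C3)c2c(OCc3ccccc3)cc(OCc3ccccc3)c([C@H]3c4c(OCc5ccccc5)cc(OCc5ccccc5)c(Br)c4O[C@H](c4cc(OCc5ccccc5)c(OCc5ccccc5)c(OCc5ccccc5)c4)[C@@H]3OCc3ccccc3)c2O[C@@H]1c1cc(OCc2ccccc2)c(OCc2ccccc2)c(OCc2ccccc2)c1)c1cc(OCc2ccccc2)c(OCc2ccccc2)c(OCc2ccccc2)c1 | intermediate
30 | epigallocatechin-(4β→8)-epigallocatechin 3-O-gallate-(4β→8)-epigallocatechin (CNP0278699.1) | O=C(O[C@@H]1[C@@H](c2c(O)cc(O)c3c2O[C@H](c2cc(O)c(O)c(O)c2)[C@H](O)C3)c2c(O)cc(O)c([C@H]3c4c(O)cc(O)cc4O[C@H](c4cc(O)c(O)c(O)c4)[C@@H]3O)c2O[C@@H]1c1cc(O)c(O)c(O)c1)c1cc(O)c(O)c(O)c1 | target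

**Step count and risks**

Total step count: 19. Longest linear sequence: 13 steps (1, 2, 5, 6, 8, 9, 12, 13, 14, 15, 16, 18, 19).

Step 8. What may go wrong: the methide carbon carries two di-ortho-substituted aryl groups, so E/Z interconversion of the quinone methide, or a stepwise path through the free benzhydryl cation, can erode facial control at C4. The resident centres of unit B can oppose the catalyst, and the methide can be consumed by the amine or by self-condensation before the enamine reaches it. Fallback: the ring construction is given up for this bond and C4(M)–C8(B) is formed by cationic flavanyl arylation. Compound 2, isolated after the first stage of step 1, is oxidised at C4 with DDQ in the presence of 2-ethoxyethanol to 4β-(2-ethoxyethoxy)-penta-O-benzyl-EGC F1. F1 is then condensed with an excess of 3 under TMSOTf in CH2Cl2 at −78 °C. Attack of C8 of 3 anti to the C2 aryl and C3 hydroxyl groups should give the 4β-linked dimer 25, where the route is rejoined for steps 16 to 19.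

Step 12. What may go wrong: the lithium hemiketal collapses at −78 °C and releases the ketone while aryllithium is still present (second addition), or the aryllithium deprotonates C3 and the lactone enolate opens to a ketene, which scrambles C3. Fallback: from 16, the lactone is opened with the magnesium amide of N,O-dimethylhydroxylamine (MeNH(OMe)·HCl, i-PrMgCl, THF, −20 °C) and the phenoxide is capped in the same flask with Et3SiCl to give the ring-opened Weinreb amide triethylsilyl ether F2. Addition of aryllithium 20 to F2 stops at the chelated tetrahedral stage and should give the aryl ketone triethylsilyl ether F3. HF·pyridine then removes the silyl group and returns 21.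

Step 18. What may go wrong: the flavan-4-yl cation attacks C6 of unit M or C6 of unit B instead of C8 of unit M, the oxophilic Lewis acid reopens the existing M–B bond and scrambles the chain, or the bromine-deactivated donor ionises too slowly. Fallback: the donor and the mode of activation are changed. Compound 28 is converted with 2-mercaptobenzothiazole and AlMe3 into 8-bromo-4β-(benzothiazol-2-ylthio)-hexa-O-benzyl-EGC F4. F4 is activated by the thiophilic salt AgBF4 in THF at 0 °C in the presence of 27; these near-neutral conditions should leave the existing interflavan bond untouched and return the protected trimer 29.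

**Further compounds**

F1 | step 8 | 4β-(2-ethoxyethoxy)-5,7,3',4',5'-penta-O-benzyl-EGC | CCOCCO[C@H]1c2c(OCc3ccccc3)cc(OCc3ccccc3)cc2O[C@H](c2cc(OCc3ccccc3)c(OCc3ccccc3)c(OCc3ccccc3)c2)[C@@H]1O
F2 | step 12 | (2R)-2-(allyloxy)-3-[2,4-bis(benzyloxy)-6-(triethylsilyloxy)phenyl]-3-(hexa-O-benzyl-EGC-8-yl)-N-methoxy-N-methylpropanamide | c1ccccc1CO[C@@H]1Cc2c(OCc3ccccc3)cc(OCc3ccccc3)c([C@@H](c3c(O[Si](CC)(CC)CC)cc(OCc4ccccc4)cc3OCc3ccccc3)[C@@H](OCC=C)C(=O)N(C)OC)c2O[C@@H]1c1cc(OCc2ccccc2)c(OCc2ccccc2)c(OCc2ccccc2)c1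
F3 | step 12 | triethylsilyl ether of ketone 21 | c1ccccc1CO[C@@H]1Cc2c(OCc3ccccc3)cc(OCc3ccccc3)c([C@@H](c3c(O[Si](CC)(CC)CC)cc(OCc4ccccc4)cc3OCc3ccccc3)[C@@H](OCC=C)C(=O)c3cc(OCc4ccccc4)c(OCc4ccccc4)c(OCc4ccccc4)c3)c2O[C@@H]1c1cc(OCc2ccccc2)c(OCc2ccccc2)c(OCc2ccccc2)c1
F4 | step 18 | 8-bromo-4β-(benzothiazol-2-ylthio)-hexa-O-benzyl-EGC | c1ccc2sc(S[C@H]3c4c(OCc5ccccc5)cc(OCc5ccccc5)c(Br)c4O[C@H](c4cc(OCc5ccccc5)c(OCc5ccccc5)c(OCc5ccccc5)c4)[C@@H]3OCc3ccccc3)nc2c1
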